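**Retrosynthetic overview**
1. Target 18 ⇐ cross-metathesis (allyl → prenyl) ⇐ benzyl ether cleavage ⇐ 5-allyl phenol 16 ⇐ aromatic Claisen rearrangement of 4-O-allyl ether 14 ⇐ benzofuran aldehyde 13.
2. 13 ⇐ acid-mediated MOM removal, cyclisation and aromatisation of keto acetal 10, ArCO–CH(Ar')–CH(OMe)2. The furan ring is the only ring formed; both benzene rings are bought.
3. 10 ⇐ oxidative 1,2-aryl shift of chalcone 9.
4. 9 ⇐ key C–C bond: intermolecular Claisen–Schmidt aldol condensation of acetophenone 3 with aldehyde 7.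
5. 3 ⇐ 2,4-dihydroxyacetophenone 1 (O-benzylation, O-methylation); 7 ⇐ 5-methoxyresorcinol 4 (bis-MOM ether, directed ortho-lithiation, DMF).

Assumption: the target has no stereocentre and no stereogenic double bond, so the "single enantiomer" is the one achiral compound; transient stereocentres (8, 10, 11, 12, 15) are racemic and are erased later.

**Route**

Step 1
Reactants: 1 2,4-dihydroxyacetophenone
Product: 2 1-[4-(benzyloxy)-2-hydroxyphenyl]ethan-1-one
Conditions: BnBr (1.05 equiv), K2CO3, acetone, reflux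
Reagents that add atoms: benzyl bromide, BrCc1ccccc1
Why: Williamson etherification is selective for O-4 because the 2-OH is hydrogen-bonded to the acetyl C=O and the 4-OH is the more acidic phenol.

Step 2
Reactants: 2 1-[4-(benzyloxy)-2-hydroxyphenyl]ethan-1-one
Product: 3 1-[4-(benzyloxy)-2-methoxyphenyl]ethan-1-one
Conditions: MeI, K2CO3, DMF, 50 °C
Reagents that add atoms: iodomethane, CI
Why: Williamson O-methylation of the remaining chelated phenol, which is the only nucleophilic site left and reacts under these more forcing conditions.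

Step 3
Reactants: 4 5-methoxyresorcinol
Product: 5 1-methoxy-3,5-bis(methoxymethoxy)benzene
Conditions: NaH, MOMCl, DMF, 0 °C to rt
Reagents that add atoms: chloromethyl methyl ether, COCCl
Why: Double Williamson-type O-alkylation of the phenoxides gives base-stable MOM ethers that also serve as directing groups for step 4.

Step 4
Reactants: 5 1-methoxy-3,5-bis(methoxymethoxy)benzene
Product: 7 4-methoxy-2,6-bis(methoxymethoxy)benzaldehyde, via aryllithium 6 (not isolated)
Conditions: n-BuLi, TMEDA, THF, 0 °C; then DMF, 0 °C to rt; H2O quench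
Reagents that add atoms: N,N-dimethylformamide, CN(C)C=O
Why: Directed ortho-metalation occurs preferentially at the carbon flanked by the two chelating OMOM groups (a stronger director than OMe), and DMF formylates the aryllithium; any minor regioisomeric aldehyde is removed by chromatography.

Step 5
Reactants: 3 1-[4-(benzyloxy)-2-methoxyphenyl]ethan-1-one; 7 4-methoxy-2,6-bis(methoxymethoxy)benzaldehyde
Product: 9 (E)-1-[4-(benzyloxy)-2-methoxyphenyl]-3-[4-methoxy-2,6-bis(methoxymethoxy)phenyl]prop-2-en-1-one, via aldol adduct 8 (not isolated)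
Conditions: KOH (aq. 50%), EtOH, rt, 24–48 h
Reagents that add atoms: none
Why: Claisen–Schmidt crossed aldol condensation joins the two fragments, since only 3 is enolisable and 7 cannot self-condense; E1cB dehydration of racemic aldol 8 gives the favoured (E)-enone, and MOM and benzyl ethers are base-stable.

Step 6
Reactants: 9 (E)-1-[4-(benzyloxy)-2-methoxyphenyl]-3-[4-methoxy-2,6-bis(methoxymethoxy)phenyl]prop-2-en-1-one
Product: 10 1-[4-(benzyloxy)-2-methoxyphenyl]-3,3-dimethoxy-2-[4-methoxy-2,6-bis(methoxymethoxy)phenyl]propan-1-one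
Conditions: PhI(OH)OTs (1.5 equiv), MeOH/CH2Cl2, rt
Reagents that add atoms: methanol, CO
Why: Oxidative chalcone rearrangement with trivalent iodine proceeds by methoxy-iodination of the enone C=C, 1,2-shift of the electron-rich β-aryl group with loss of PhI, and capture of the oxocarbenium ion by MeOH; the new stereocentre is racemic and is destroyed in step 8.

Step 7
Reactants: 10 1-[4-(benzyloxy)-2-methoxyphenyl]-3,3-dimethoxy-2-[4-methoxy-2,6-bis(methoxymethoxy)phenyl]propan-1-one
Product: 12 [4-(benzyloxy)-2-methoxyphenyl](4-hydroxy-2,6-dimethoxy-2,3-dihydro-1-benzofuran-3-yl)methanone, via diphenol acetal 11 (not isolated)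
Conditions: conc. HCl (cat.), MeOH, rt to 40 °C, stopped as soon as 10 is consumed
Reagents that add atoms: none
Why: Acid methanolysis removes both MOM groups and one of the two equivalent phenols closes onto the acetal carbon (transacetalisation); the ring is symmetric so there is no regiochemical issue, and the two stereocentres (racemic cis/trans mixture) are erased in step 8.

Step 8
Reactants: 12 [4-(benzyloxy)-2-methoxyphenyl](4-hydroxy-2,6-dimethoxy-2,3-dihydro-1-benzofuran-3-yl)methanone
Product: 13 2-[4-(benzyloxy)-2-methoxyphenyl]-4-hydroxy-6-methoxy-1-benzofuran-3-carbaldehyde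
Conditions: p-TsOH·H2O (0.5 equiv), (CF3)2CHOH, rt
Reagents that add atoms: none
Why: In strongly ionising, non-nucleophilic HFIP the cyclic methyl acetal opens to the oxocarbenium/aldehyde, the phenol recloses on the aryl ketone and cyclodehydration gives the aromatic 2-aryl-3-formylbenzofuran with loss of MeOH (acid-mediated ring-opening/recyclisation).

Step 9
Reactants: 13 2-[4-(benzyloxy)-2-methoxyphenyl]-4-hydroxy-6-methoxy-1-benzofuran-3-carbaldehyde
Product: 14 4-(allyloxy)-2-[4-(benzyloxy)-2-methoxyphenyl]-6-methoxy-1-benzofuran-3-carbaldehyde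
Conditions: allyl bromide, K2CO3, DMF, 60 °C
Reagents that add atoms: allyl bromide, C=CCBr
Why: Williamson O-allylation of the only free phenol; mild heating overcomes its hydrogen bond to the aldehyde, which is non-enolisable and base-stable.

Step 10
Reactants: 14 4-(allyloxy)-2-[4-(benzyloxy)-2-methoxyphenyl]-6-methoxy-1-benzofuran-3-carbaldehyde
Product: 16 5-allyl-2-[4-(benzyloxy)-2-methoxyphenyl]-4-hydroxy-6-methoxy-1-benzofuran-3-carbaldehyde, via dienone 15 (not isolated)
Conditions: PhNEt2, 190 °C, sealed tube, Ar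
Reagents that add atoms: none
Why: Aromatic Claisen [3,3]-sigmatropic rearrangement delivers the allyl group to C5, the only free ortho position (the other is the ring-fusion carbon C3a), and dienone 15 tautomerises to the phenol, erasing its transient stereocentre.

Step 11
Reactants: 16 5-allyl-2-[4-(benzyloxy)-2-methoxyphenyl]-4-hydroxy-6-methoxy-1-benzofuran-3-carbaldehyde
Product: 17 5-allyl-4-hydroxy-2-(4-hydroxy-2-methoxyphenyl)-6-methoxy-1-benzofuran-3-carbaldehyde
Conditions: BCl3 (3 equiv), C6HMe5 (5 equiv), CH2Cl2, −78 °C; then H2O quench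
Reagents that add atoms: none
Why: Lewis-acid debenzylation with a cation scavenger: BCl3 ionises the aryl benzyl ether at −78 °C and pentamethylbenzene traps the benzyl cation (Friedel–Crafts), sparing the terminal alkene, aldehyde and methyl ethers; it is done before the acid-sensitive prenyl group exists.

Step 12
Reactants: 17 5-allyl-4-hydroxy-2-(4-hydroxy-2-methoxyphenyl)-6-methoxy-1-benzofuran-3-carbaldehyde
Product: 18 4-hydroxy-2-(4-hydroxy-2-methoxyphenyl)-6-methoxy-5-(3-methylbut-2-en-1-yl)-1-benzofuran-3-carbaldehyde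
Conditions: 2-methyl-2-butene (excess), second-generation Grubbs catalyst (H2IMes)(PCy3)Cl2Ru=CHPh (5 mol %), CH2Cl2, 40 °C
Reagents that add atoms: 2-methyl-2-butene, CC=C(C)C
Why: Olefin cross-metathesis of the terminal allyl group with 2-methyl-2-butene releases propene and gives the trisubstituted prenyl alkene (no E/Z issue); the catalyst tolerates free phenols and the aldehyde.

**Compound list**
1 | 2,4-dihydroxyacetophenone | CC(=O)c1ccc(O)cc1O | starting material
2 | 1-[4-(benzyloxy)-2-hydroxyphenyl]ethan-1-one | CC(=O)c1ccc(OCc2ccccc2)cc1O | intermediate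
3 | 1-[4-(benzyloxy)-2-methoxyphenyl]ethan-1-one | CC(=O)c1ccc(OCc2ccccc2)cc1OC | intermediate
4 | 5-methoxyresorcinol (5-methoxybenzene-1,3-diol) | COc1cc(O)cc(O)c1 | starting material
5 | 1-methoxy-3,5-bis(methoxymethoxy)benzene | COCOc1cc(OC)cc(OCOC)c1 | intermediate
6 | [4-methoxy-2,6-bis(methoxymethoxy)phenyl]lithium | [Li]c1c(OCOC)cc(OC)cc1OCOC | intermediate (not isolated)
7 | 4-methoxy-2,6-bis(methoxymethoxy)benzaldehyde | COCOc1cc(OC)cc(OCOC)c1C=O | intermediate
8 | 1-[4-(benzyloxy)-2-methoxyphenyl]-3-hydroxy-3-[4-methoxy-2,6-bis(methoxymethoxy)phenyl]propan-1-one (racemic) | COCOc1cc(OC)cc(OCOC)c1C(O)CC(=O)c1ccc(OCc2ccccc2)cc1OC | intermediate (not isolated)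
9 | (E)-1-[4-(benzyloxy)-2-methoxyphenyl]-3-[4-methoxy-2,6-bis(methoxymethoxy)phenyl]prop-2-en-1-one | COCOc1cc(OC)cc(OCOC)c1/C=C/C(=O)c1ccc(OCc2ccccc2)cc1OC | intermediate
10 | 1-[4-(benzyloxy)-2-methoxyphenyl]-3,3-dimethoxy-2-[4-methoxy-2,6-bis(methoxymethoxy)phenyl]propan-1-one (racemic) | COC(OC)C(c1c(OCOC)cc(OC)cc1OCOC)C(=O)c1ccc(OCc2ccccc2)cc1OC | intermediate
11 | 1-[4-(benzyloxy)-2-methoxyphenyl]-2-(2,6-dihydroxy-4-methoxyphenyl)-3,3-dimethoxypropan-1-one (racemic) | COC(OC)C(c1c(O)cc(OC)cc1O)C(=O)c1ccc(OCc2ccccc2)cc1OC | intermediate (not isolated)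
12 | [4-(benzyloxy)-2-methoxyphenyl](4-hydroxy-2,6-dimethoxy-2,3-dihydro-1-benzofuran-3-yl)methanone (racemic cis/trans mixture, stereocentres not controlled) | COC1Oc2cc(OC)cc(O)c2C1C(=O)c1ccc(OCc3ccccc3)cc1OC | intermediate
13 | 2-[4-(benzyloxy)-2-methoxyphenyl]-4-hydroxy-6-methoxy-1-benzofuran-3-carbaldehyde | COc1cc(OCc2ccccc2)ccc1-c1oc2cc(OC)cc(O)c2c1C=O | intermediate
14 | 4-(allyloxy)-2-[4-(benzyloxy)-2-methoxyphenyl]-6-methoxy-1-benzofuran-3-carbaldehyde | COc1cc(OCc2ccccc2)ccc1-c1oc2cc(OC)cc(OCC=C)c2c1C=O | intermediate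
15 | 5-allyl-2-[4-(benzyloxy)-2-methoxyphenyl]-6-methoxy-4-oxo-4,5-dihydro-1-benzofuran-3-carbaldehyde (racemic) | C=CCC1C(OC)=Cc2oc(-c3ccc(OCc4ccccc4)cc3OC)c(C=O)c2C1=O | intermediate (not isolated)
16 | 5-allyl-2-[4-(benzyloxy)-2-methoxyphenyl]-4-hydroxy-6-methoxy-1-benzofuran-3-carbaldehyde | COc1cc(OCc2ccccc2)ccc1-c1oc2cc(OC)c(CC=C)c(O)c2c1C=O | intermediate
17 | 5-allyl-4-hydroxy-2-(4-hydroxy-2-methoxyphenyl)-6-methoxy-1-benzofuran-3-carbaldehyde | COc1cc(O)ccc1-c1oc2cc(OC)c(CC=C)c(O)c2c1C=O | intermediate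
18 | 4-hydroxy-2-(4-hydroxy-2-methoxyphenyl)-6-methoxy-5-(3-methylbut-2-en-1-yl)-1-benzofuran-3-carbaldehyde (achiral) | COc1cc(O)ccc1-c1oc2cc(OC)c(CC=C(C)C)c(O)c2c1C=O | target

**Totals**
Total step count: 12. Longest linear sequence: 10 steps (1 → 18 via steps 1, 2, 5–12; the branch from 4 via steps 3, 4, 5–12 is equally long).

**Three steps most likely to fail, with fallbacks**

The first is step 6. Ring B of chalcone 9 is a very electron-rich trioxygenated arene that PhI(OH)OTs can attack directly, and the liberated TsOH can strip MOM groups early. The fallback sets out from 9 and comes back at 12, replacing the oxidative aryl shift by an epoxide/acyl-shift sequence. Weitz–Scheffer epoxidation of 9 (H2O2, NaOH, MeOH/THF, 0 °C) gives the racemic trans-epoxy ketone F1. Catalytic BF3·OEt2 in CH2Cl2 at −40 °C opens the epoxide at the benzylic carbon and triggers a 1,2-aroyl shift (Meinwald-type rearrangement) to the α-formyl ketone F2, which has the carbon skeleton of 10. Catalytic HCl in MeOH then removes the MOM groups and closes the cyclic methyl acetal, giving 12.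

The second is step 8, whose failure mode can already start in step 7. The cyclic acetal 12 can lose MeOH irreversibly to the isomeric 3-aroylbenzofuran instead of reopening to the 3-formyl-2-aryl isomer. The fallback sets out from 10 and comes back at 13, and makes the formyl carbon non-electrophilic before ring closure. Treating 10 with propane-1,3-dithiol and BF3·OEt2 (CH2Cl2, 0 °C to rt, short reaction time to spare the benzyl ether) converts the dimethyl acetal into a dithiane and cleaves the MOM ethers. The phenol can then only condense with the aryl ketone, giving the dithiane-protected benzofuran F3. Hydrolysis of the dithiane (MeI, CaCO3, MeCN/H2O, 45 °C) returns aldehyde 13.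

The third is step 11. BCl3 may also attack the aryl methyl ethers or the allyl group, or the boron chelate of the hydroxy aldehyde may be hard to break. The fallback sets out from 13 and comes back at 17, swapping the protecting group before any alkene is present. Hydrogenolysis of 13 (H2, Pd/C, EtOAc, rt, stopped at debenzylation) gives the diphenol F4. The non-chelated 4'-OH is silylated selectively (TIPSCl, imidazole, DMF, 0 °C) to the mono-TIPS ether F5. O-Allylation of the chelated 4-OH (allyl bromide, K2CO3, acetone, reflux) gives the allyl ether F6. Claisen rearrangement (PhNEt2, 190 °C) gives the C-allyl phenol F7. TBAF (THF, 0 °C) removes the silyl group to give 17.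

Further compounds
F1 | step 6 | trans-[4-(benzyloxy)-2-methoxyphenyl]{3-[4-methoxy-2,6-bis(methoxymethoxy)phenyl]oxiran-2-yl}methanone (racemic, one enantiomer drawn) | COCOc1cc(OC)cc(OCOC)c1[C@H]1O[C@@H]1C(=O)c1ccc(OCc2ccccc2)cc1OC
F2 | step 6 | 3-[4-(benzyloxy)-2-methoxyphenyl]-2-[4-methoxy-2,6-bis(methoxymethoxy)phenyl]-3-oxopropanal (racemic) | O=CC(c1c(OCOC)cc(OC)cc1OCOC)C(=O)c1ccc(OCc2ccccc2)cc1OC
F3 | step 8 | 2-[4-(benzyloxy)-2-methoxyphenyl]-3-(1,3-dithian-2-yl)-6-methoxy-1-benzofuran-4-ol | COc1cc(OCc2ccccc2)ccc1-c1oc2cc(OC)cc(O)c2c1C1SCCCS1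
F4 | step 11 | 4-hydroxy-2-(4-hydroxy-2-methoxyphenyl)-6-methoxy-1-benzofuran-3-carbaldehyde | COc1cc(O)ccc1-c1oc2cc(OC)cc(O)c2c1C=O
F5 | step 11 | 4-hydroxy-6-methoxy-2-{2-methoxy-4-[(triisopropylsilyl)oxy]phenyl}-1-benzofuran-3-carbaldehyde | COc1cc(O[Si](C(C)C)(C(C)C)C(C)C)ccc1-c1oc2cc(OC)cc(O)c2c1C=O
F6 | step 11 | 4-(allyloxy)-6-methoxy-2-{2-methoxy-4-[(triisopropylsilyl)oxy]phenyl}-1-benzofuran-3-carbaldehyde | COc1cc(O[Si](C(C)C)(C(C)C)C(C)C)ccc1-c1oc2cc(OC)cc(OCC=C)c2c1C=O
F7 | step 11 | 5-allyl-4-hydroxy-6-methoxy-2-{2-methoxy-4-[(triisopropylsilyl)oxy]phenyl}-1-benzofuran-3-carbaldehyde | COc1cc(O[Si](C(C)C)(C(C)C)C(C)C)ccc1-c1oc2cc(OC)c(CC=C)c(O)c2c1C=O
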